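| flask | electrophile | protonated nucleophile | gas | remark | time |
|---|---|---|---|---|---|
| Monday's | 0.015 M | 8 mM | 0.68 mM (held) | run made earlier |  |
| Friday's | 0.0050 M | 8 mM | 0.68 mM (held) | run made earlier |  |
| noon | 0.010 M | 8.00 mM | 0.68 mM (held) |  | 5.0 min |
| dawn | 0.010 M | 12.0 mM | 0.68 mM (held) |  | 5.0 min |

| run | time / s | electrophile / % | target / % |
|---|---|---|---|
| Monday's | 10.0 | 87 | 11 |
| Monday's | 12.0 | 81 | 11 |
| Monday's | 20.0 | 79 | 16 |
| Monday's | 30.0 | 70 | 20 |
| Monday's | 50.0 | 65 | 24 |
| Monday's | 60.0 | 65 | 17 |
| Friday's | 10.0 | 88 | 14 |
| Friday's | 20.0 | 74 | 18 |
| Friday's | 30.0 | 64 | 23 |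
| Friday's | 40.0 | 57 | 22 |
| Friday's | 50.0 | 54 | 26 |
| Friday's | 60.0 | 48 | 23 |

(readings scatter by 2 percentage points)
- at the start none of the gas is in solution
- part of the electrophile that has reacted at the end, noon
- part of the electrophile that has reacted at the end, dawn
- what raising the concentration of protonated nucleophile from its lowest to its highest value here does to the part of the electrophile that has reacted (changes below 5 percentage points count as none) (it falls / it rises / no change)

1. At early times Monday's run and Friday's run kept 87% and 88% of their electrophile at 10.0 s, so the first loss looked first order in electrophile. Later, Monday's run stood at 65% and 65%, and I read a stop.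

2. Target stood still late in Friday's run. I took its making there to equal its loss, so electrophile over target gave the ratio of the loss constant to the making constant, the selectivity factor: 2.08, a reading from 4 scattered points, which I took as 2.

3. My own reckoning assumed that protonated nucleophile was the limiting reagent: each electrophile reacted cost one, and each target lost cost a second. With a the electrophile fraction left and the factor taken as 2, target is a(1 − a), and the stop comes where (1 − a)(2 − a) equals protonated nucleophile over electrophile charged. For Monday's run this gave 38.5% reacted, against 35.0% read.

4. My bench note said to expect 52.5% reacted at noon and 70.4% at dawn. It also said not to extend the wait, since 5.0 min is far longer than the 50.0 s by which Monday's readings stood flat.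

5. The forecast gave 72% (60% to 80%) for noon and 91% (72% to 98%) for dawn, with the reacted part: it rises. Of target it said: “it probably reacts onward, but that doesn't affect electrophile loss”.

6. The flasks gave 51.2% at noon and 69.0% at dawn, below the forecast's ranges; the reacted part: it rises, by 18 percentage points.

    nucleophile + target → over-reaction product (k = 5.25 M⁻¹ s⁻¹)
    electrophile + nucleophile → acid set free + target (k = 2.25 M⁻¹ s⁻¹)
    nucleophile + acid set free ⇌ protonated nucleophile, settled at all times (K = 930 M⁻¹)
    gas ⇌ free base, rate k4*(csat - [free base]) (kL = 24.9 s⁻¹)
    acid set free + free base ⇌ salt of the base, settled at all times (K = 1.64 × 10⁷ M⁻¹)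

The neighbouring flask was like dawn but charged with 0.040 M of electrophile. The same reckoning gave 24.2% reacted, and the flask gave 23.7%. Its electrophile over target ended at 4.41, above the factor of 2.08, with the nucleophile at 0 M. Dawn ended at 1.69, below it. The neighbour finished with 17.3% target and 6.35% over-reaction product.

All runs were generated by integration from invented constants.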